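The easy step is the balance of E, the substrate: in this closed flask 38 mM = cE + cJ + cD + cQ, with Q among the proposed products of E. Q was not read, and neither was E.

| flask | E | remark | time |
|---|---|---|---|
| red | 38 mM | the very flask that is asked about, followed so far |  |
| flask | 38 mM |  | 50 min |

red run (percent of the E charged)

| time / min | J / % | D / % |
|---|---|---|
| 2.00 | 1.9 | 3.4 |
| 3.00 | 1.1 | 4.7 |
| 6.00 | 4.5 | 6.3 |
| 10.0 | 4.8 | 12.7 |
| 15.0 | 6.0 | 17.6 |
| 25.0 | 12.7 | 25.1 |

(standard deviation of a reading: 1 percentage point)

* concentration of J at 50 min, in mM
* concentration of D at 50 min, in mM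
* concentration of E at 50 min, in mM

- the earlier runs were read with a standard deviation of 1 percentage point
- steps that have been proposed: E -> J; E -> Q; Q <-> D; E -> D; J -> Q

So the red run gives a ceiling for cE, not a value. At 25.0 min the readings of J and D sum to 37.8%, which leaves E at most 62.2% of the charge, within the scatter of those readings. Taking the loss of E as first order, we call the lower bound on its apparent first-order constant the visible constant, 0.0190 min⁻¹. At 50 min it puts cE at or below 14.7 mM.

Now turn the question round. For E to be down to 10.0% of its charge at 50 min, the constant has to be 0.0460 min⁻¹, which is 2.42 times the visible one. Q would then hold 30.5% of the charge at 25.0 min, in a pool that was not read. We commit to the ceiling and to no value beneath it.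

The forecast gives cJ 7 mM, cD 15 mM and cE 14 mM, and finds “no clear sign of a missing pool”.

The flask gives cJ 4.88 mM, cD 13.0 mM and cE 1.95 mM.

    E → J (k = 0.00840 min⁻¹)
    E → Q (k = 0.0370 min⁻¹)
    Q ⇌ D (K = 0.730, k = 0.0590 min⁻¹)
    E → D (k = 0.0140 min⁻¹)
    J → Q (k = 0.00120 min⁻¹)

So cE lies under our reckoned ceiling of 14.7 mM. At 10.8 min the half-life of E by the step to Q, 19 min, is shorter than the 50 min by the step to D, and at 50.0 min Q holds 47.9% of the charge.

In the neighbouring flask, read at 12 min with the same charge, 0.0190 min⁻¹ puts cE at or below 30.3 mM. The computed value there is 18.6 mM.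

The earlier runs and the new flask come from a simulation from invented constants.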